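The route rests on cutting the dihydrofuran ring at C3–C3a and O1–C7a, which separates ring A, as a para-formyl aryl iodide, from an O1–C2–C3 unit carried by an enantioenriched cis-epoxide of the syringyl fragment. A palladium/norbornene (Catellani) cascade exploits the substitution of ring A: C7a bears the iodide, its neighbour C7 is blocked by methoxy, and the other neighbour, C3a, is the only ortho position still carrying hydrogen. In one operation C3a is alkylated by the epoxide carbon that becomes C3 (with inversion) and the released alkoxide closes O1–C7a, giving the trans-2,3-disubstituted ring. The epoxide carries a pivaloyl-protected phenol and a silyl-protected primary alcohol; four routine steps then finish the target.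

Key step: step 6

Remark on the chemistry: ring A carries its C5 carbon through the key step as a formyl group (the iodide is a catalogue compound); the disconnection and both skeletons are unchanged, an acceptor sits para to C7a for the C–O bond formation, and the pivalate stays on the syringyl oxygen until the last reduction, so that no free phenol meets an oxidant.

Remark on the chemistry: the absolute sense of the two asymmetric epoxidations named below is assigned by analogy with cis-β-methylstyrene (manganese-salen) and with simple Z-allylic alcohols (titanium-tartrate).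

Step 1
Reactants: 1 4-bromo-2,6-dimethoxyphenol
Product: 2 4-bromo-2,6-dimethoxyphenyl pivalate
Conditions: PivCl, Et3N, DMAP (cat.), CH2Cl2, 0 °C to rt
Reagents that add atoms: pivaloyl chloride, CC(C)(C)C(=O)Cl
Why: O-acylation of the phenol under nucleophilic catalysis masks the oxygen as a hindered, base-stable and electron-withdrawing ester.

Step 2
Reactants: 3 propargyl alcohol
Product: 4 tert-butyldimethyl(prop-2-yn-1-yloxy)silane
Conditions: TBSCl, imidazole, CH2Cl2, 0 °C to rt
Reagents that add atoms: tert-butyldimethylsilyl chloride, CC(C)(C)[Si](C)(C)Cl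
Why: Silylation of a primary alcohol through the N-silylimidazolium ion gives the protected alkyne for the coupling.

Step 3
Reactants: 2 4-bromo-2,6-dimethoxyphenyl pivalate, 4 tert-butyldimethyl(prop-2-yn-1-yloxy)silane
Product: 5 4-[3-(tert-butyldimethylsilyloxy)prop-1-yn-1-yl]-2,6-dimethoxyphenyl pivalate
Conditions: PdCl2(PPh3)2 (3 mol %), CuI (5 mol %), Et3N, DMF, 70 °C
Reagents that add atoms: none
Why: Sonogashira coupling (oxidative addition of the aryl bromide to zerovalent palladium, transmetalation from the copper acetylide, reductive elimination) joins the fragments, and the pivalate and silyl ether tolerate the amine base.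

Step 4
Reactants: 5 4-[3-(tert-butyldimethylsilyloxy)prop-1-yn-1-yl]-2,6-dimethoxyphenyl pivalate
Product: 6 4-[(1Z)-3-(tert-butyldimethylsilyloxy)prop-1-en-1-yl]-2,6-dimethoxyphenyl pivalate
Conditions: H2 (1 atm), 5% Pd/CaCO3 poisoned with Pb(OAc)2, quinoline, EtOAc, rt
Reagents that add atoms: none
Why: Semihydrogenation by syn addition of hydrogen on lead-poisoned palladium should give the Z-alkene, with quinoline holding back over-reduction and isomerisation.

Step 5
Reactants: 6 4-[(1Z)-3-(tert-butyldimethylsilyloxy)prop-1-en-1-yl]-2,6-dimethoxyphenyl pivalate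
Product: 7 4-[(2R,3S)-3-(tert-butyldimethylsilyloxymethyl)oxiran-2-yl]-2,6-dimethoxyphenyl pivalate (cis-epoxide)
Conditions: (R,R)-N,N'-bis(3,5-di-tert-butylsalicylidene)-1,2-cyclohexanediaminomanganese chloride (5 mol %), 4-phenylpyridine N-oxide (20 mol %), aq. NaOCl (buffered, pH 11.3), CH2Cl2, 0 °C
Reagents that add atoms: sodium hypochlorite, [Na+].[O-]Cl
Why: Jacobsen–Katsuki epoxidation of a cis-disubstituted aryl alkene, in which the (R,R)-salen ligand should direct oxygen to one enantioface of the Z-alkene and so set both epoxide carbons at once (benzylic carbon R, neighbouring carbon S).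

Step 6
Reactants: 7 4-[(2R,3S)-3-(tert-butyldimethylsilyloxymethyl)oxiran-2-yl]-2,6-dimethoxyphenyl pivalate, 8 4-iodo-3-methoxybenzaldehyde
Product: 9 (2S,3R)-3-(tert-butyldimethylsilyloxymethyl)-2-[3,5-dimethoxy-4-(pivaloyloxy)phenyl]-7-methoxy-2,3-dihydrobenzofuran-5-carbaldehyde (trans)
Conditions: Pd(OAc)2 (10 mol %), P(2-furyl)3 (25 mol %), norbornene (2 equiv), Cs2CO3 (2.5 equiv), MeCN, 85 °C
Reagents that add atoms: none
Why: Proposed new method: oxidative addition of the C7a–I bond of 8 to zerovalent palladium, carbopalladation of norbornene and metalation of the neighbouring C3a–H should give a five-membered palladacycle of divalent palladium, which is expected to attack epoxide 7 from the rear at the carbon bearing CH2OSi (through tetravalent palladium) and to forge C3–C3a by reductive elimination, after which norbornene departs by β-carbon elimination. The closest known reaction type is the palladium/norbornene annulation of ortho-substituted aryl iodides with terminal epoxides to 2,3-dihydrobenzofurans; an internal aryl epoxide has not been used in it. The dihydrofuran ring is closed by intramolecular C(aryl)–O reductive elimination from a six-membered arylpalladium alkoxide chelate (ipso etherification at C7a), which the formyl group para to C7a should accelerate. No stereocentre is created: C2 keeps the configuration of the benzylic epoxide carbon and C3 is inverted, so the cis-epoxide is translated into the trans (2S,3R) ring. The step needs alkylation at C3a only and ring opening at the non-benzylic epoxide carbon: the C7 methoxy group blocks the second ortho position, the pivalate makes the syringyl ring too electron-poor for benzylic ionisation and survives carbonate (a free para-phenoxide would destroy the epoxide through a quinone methide), and the silyl ether neither deactivates the reacting carbon as an ester would nor can migrate to the alkoxide. Attack at the benzylic carbon and palladium-mediated isomerisation of the epoxide to a ketone remain the unproven points.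

Step 7
Reactants: 9 (2S,3R)-3-(tert-butyldimethylsilyloxymethyl)-2-[3,5-dimethoxy-4-(pivaloyloxy)phenyl]-7-methoxy-2,3-dihydrobenzofuran-5-carbaldehyde
Product: 10 (2S,3R)-2-[3,5-dimethoxy-4-(pivaloyloxy)phenyl]-3-(hydroxymethyl)-7-methoxy-2,3-dihydrobenzofuran-5-carbaldehyde
Conditions: HF·pyridine, pyridine, THF, 0 °C to rt
Reagents that add atoms: none
Why: Fluoride-mediated desilylation of the primary silyl ether under buffered conditions should leave the aryl pivalate, the aldehyde and both stereocentres untouched.

Step 8
Reactants: 10 (2S,3R)-2-[3,5-dimethoxy-4-(pivaloyloxy)phenyl]-3-(hydroxymethyl)-7-methoxy-2,3-dihydrobenzofuran-5-carbaldehyde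
Product: 11 ethyl (2E)-3-{(2S,3R)-2-[3,5-dimethoxy-4-(pivaloyloxy)phenyl]-3-(hydroxymethyl)-7-methoxy-2,3-dihydrobenzofuran-5-yl}prop-2-enoate
Conditions: Ph3P=CHCO2Et, toluene, 60 °C
Reagents that add atoms: ethyl (triphenylphosphoranylidene)acetate, CCOC(=O)C=P(c1ccccc1)(c1ccccc1)c1ccccc1
Why: Wittig olefination with a stabilised ylide runs under neutral conditions and should give the E-enoate, the free primary alcohol and the pivalate being inert.

Step 9
Reactants: 11 ethyl (2E)-3-{(2S,3R)-2-[3,5-dimethoxy-4-(pivaloyloxy)phenyl]-3-(hydroxymethyl)-7-methoxy-2,3-dihydrobenzofuran-5-yl}prop-2-enoate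
Product: 12 (2E)-3-[(2S,3R)-2-(4-hydroxy-3,5-dimethoxyphenyl)-3-(hydroxymethyl)-7-methoxy-2,3-dihydrobenzofuran-5-yl]prop-2-en-1-ol
Conditions: i-Bu2AlH (6 equiv), CH2Cl2, −78 to 0 °C; aq. potassium sodium tartrate
Reagents that add atoms: none
Why: Hydride reduction with excess i-Bu2AlH should effect 1,2-reduction of the enoate to the allylic alcohol and reductive cleavage of the aryl pivalate in the same operation, so the triol arises without an oxidation in the presence of the free phenol.

Step 10
Reactants: 12 (2E)-3-[(2S,3R)-2-(4-hydroxy-3,5-dimethoxyphenyl)-3-(hydroxymethyl)-7-methoxy-2,3-dihydrobenzofuran-5-yl]prop-2-en-1-ol, 13 4-hydroxybenzoic acid (3 equiv)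
Product: 14 quiquesetinerviusin B
Conditions: PPh3 (3 equiv), DIAD (3 equiv), THF, 0 °C to rt
Reagents that add atoms: none
Why: Mitsunobu esterification activates only the two primary alcohols as alkoxyphosphonium ions, and the carboxylate of 13, far more acidic than any phenol present, should displace them, so both esters form while the three phenols stay free and no stereocentre is touched.

Compound list
1 | 4-bromo-2,6-dimethoxyphenol | COc1cc(Br)cc(OC)c1O | starting material
2 | 4-bromo-2,6-dimethoxyphenyl pivalate | COc1cc(Br)cc(OC)c1OC(=O)C(C)(C)C | intermediate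
3 | propargyl alcohol | OCC#C | starting material
4 | tert-butyldimethyl(prop-2-yn-1-yloxy)silane | C#CCO[Si](C)(C)C(C)(C)C | intermediate
5 | 4-[3-(tert-butyldimethylsilyloxy)prop-1-yn-1-yl]-2,6-dimethoxyphenyl pivalate | COc1cc(C#CCO[Si](C)(C)C(C)(C)C)cc(OC)c1OC(=O)C(C)(C)C | intermediate
6 | 4-[(1Z)-3-(tert-butyldimethylsilyloxy)prop-1-en-1-yl]-2,6-dimethoxyphenyl pivalate | COc1cc(/C=C\CO[Si](C)(C)C(C)(C)C)cc(OC)c1OC(=O)C(C)(C)C | intermediate
7 | 4-[(2R,3S)-3-(tert-butyldimethylsilyloxymethyl)oxiran-2-yl]-2,6-dimethoxyphenyl pivalate (cis) | COc1cc([C@H]2O[C@H]2CO[Si](C)(C)C(C)(C)C)cc(OC)c1OC(=O)C(C)(C)C | intermediate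
8 | 4-iodo-3-methoxybenzaldehyde | COc1cc(C=O)ccc1I | starting material
9 | (2S,3R)-3-(tert-butyldimethylsilyloxymethyl)-2-[3,5-dimethoxy-4-(pivaloyloxy)phenyl]-7-methoxy-2,3-dihydrobenzofuran-5-carbaldehyde | COc1cc([C@H]2Oc3c(OC)cc(C=O)cc3[C@@H]2CO[Si](C)(C)C(C)(C)C)cc(OC)c1OC(=O)C(C)(C)C | intermediate
10 | (2S,3R)-2-[3,5-dimethoxy-4-(pivaloyloxy)phenyl]-3-(hydroxymethyl)-7-methoxy-2,3-dihydrobenzofuran-5-carbaldehyde | COc1cc([C@H]2Oc3c(OC)cc(C=O)cc3[C@@H]2CO)cc(OC)c1OC(=O)C(C)(C)C | intermediate
11 | ethyl (2E)-3-{(2S,3R)-2-[3,5-dimethoxy-4-(pivaloyloxy)phenyl]-3-(hydroxymethyl)-7-methoxy-2,3-dihydrobenzofuran-5-yl}prop-2-enoate | COc1cc([C@H]2Oc3c(OC)cc(/C=C/C(=O)OCC)cc3[C@@H]2CO)cc(OC)c1OC(=O)C(C)(C)C | intermediate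
12 | (2E)-3-[(2S,3R)-2-(4-hydroxy-3,5-dimethoxyphenyl)-3-(hydroxymethyl)-7-methoxy-2,3-dihydrobenzofuran-5-yl]prop-2-en-1-ol | COc1cc([C@H]2Oc3c(OC)cc(/C=C/CO)cc3[C@@H]2CO)cc(OC)c1O | intermediate
13 | 4-hydroxybenzoic acid | OC(=O)c1ccc(O)cc1 | starting material
14 | quiquesetinerviusin B, (2E)-3-[(2S,3R)-2-(4-hydroxy-3,5-dimethoxyphenyl)-3-{[(4-hydroxybenzoyl)oxy]methyl}-7-methoxy-2,3-dihydrobenzofuran-5-yl]prop-2-en-1-yl 4-hydroxybenzoate | COc1cc([C@H]2Oc3c(OC)cc(/C=C/COC(=O)c4ccc(O)cc4)cc3[C@@H]2COC(=O)c2ccc(O)cc2)cc(OC)c1O | target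

Total step count: 10. Longest linear sequence: 9 steps (1, 2, 5, 6, 7, 9, 10, 11, 12, 14).

Steps most likely to fail

1. Step 6 (the new annulation). The palladacycle may attack the benzylic epoxide carbon and give the 3-aryl regioisomer, it may fail to add to a secondary carbon at all, or zerovalent palladium may isomerise the aryl epoxide to a ketone. The fallback uses known chemistry and a different disconnection: C3–C3a by cross-coupling, the C3 hydrogen by asymmetric hydroboration, and O1–C2 by acid-mediated etherification. It sets out from alkyne 5 and comes back to the route at aldehyde 10. Copper-catalysed syn-hydroboration of 5 (B2pin2, CuCl, Xantphos, cat. NaOt-Bu, i-PrOH) should place boron on the alkyne carbon remote from the aryl group and give the alkenyl pinacolboronate F1. Commercial 5-bromovanillin is converted with ethylene glycol (TsOH, toluene, reflux) into the dioxolane-protected bromophenol F2. Suzuki–Miyaura coupling of F1 with F2 (PdCl2(dppf), K3PO4, dioxane/water, 80 °C) then gives, with retention of double-bond geometry, the trisubstituted alkene F3. Brown asymmetric hydroboration of F3 with monoisopinocampheylborane (the enantiomer that adds hydrogen to the face of C3 giving the R configuration), followed by oxidation with NaBO3·4H2O, puts hydrogen on C3 and hydroxyl on the benzylic carbon C2 and gives the alcohol F4. Acid treatment of F4 (BF3·OEt2 in CH2Cl2, then aqueous HCl in THF) closes O1–C2 through the benzylic cation to the thermodynamically preferred trans ring, with C3 dictating the configuration at C2, and removes the dioxolane and the silyl ether, which gives 10.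

2. Step 5 (asymmetric epoxidation). Stepwise, radical-type collapse at the manganese centre can leak to the trans-epoxide and erode enantiofacial discrimination, and the bulky allylic silyl ether may lower it further. The fallback replaces ligand-controlled oxygen transfer by a hydroxyl-directed, concerted one; it sets out from Z-alkene 6 and comes back at epoxide 7. Desilylation of 6 (Bu4NF, AcOH, THF) gives the Z-allylic alcohol F5. Sharpless asymmetric epoxidation of F5 (Ti(Oi-Pr)4, L-(+)-diisopropyl tartrate, t-BuOOH, 4 Å molecular sieves, CH2Cl2, −20 °C) cannot scramble the alkene geometry and should give the cis-epoxy alcohol F6, whose enantiomeric purity can be raised by crystallisation of a derivative if needed. Silylation of F6 (TBSCl, imidazole, CH2Cl2) returns 7.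

3. Step 10 (double Mitsunobu esterification). The activated cinnamyl alcohol may ionise and suffer allylic transposition, ring A may participate at the activated C3 hydroxymethyl carbon, a phenol may be O-alkylated, or the second esterification may stall. The fallback activates the acid instead of the alcohols and masks the phenols; it sets out from triol 12 and comes back at target 14. Chemoselective acetylation of the phenoxide (Ac2O, K2CO3, acetone, rt) gives the aryl acetate F7. Steglich esterification of both primary alcohols of F7 with commercial 4-acetoxybenzoic acid (EDC·HCl, DMAP, CH2Cl2) gives the triacetate F8. Aminolysis of the three phenolic acetates of F8 with pyrrolidine (THF, 0 °C to rt), which should leave the two alkyl benzoates intact, gives 14.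

Further compounds
F1 | step 6 | 4-[(1Z)-3-(tert-butyldimethylsilyloxy)-2-(4,4,5,5-tetramethyl-1,3,2-dioxaborolan-2-yl)prop-1-en-1-yl]-2,6-dimethoxyphenyl pivalate | COc1cc(/C=C(CO[Si](C)(C)C(C)(C)C)/B2OC(C)(C)C(C)(C)O2)cc(OC)c1OC(=O)C(C)(C)C
F2 | step 6 | 2-bromo-4-(1,3-dioxolan-2-yl)-6-methoxyphenol | COc1cc(C2OCCO2)cc(Br)c1O
F3 | step 6 | 4-[(1Z)-3-(tert-butyldimethylsilyloxy)-2-[5-(1,3-dioxolan-2-yl)-2-hydroxy-3-methoxyphenyl]prop-1-en-1-yl]-2,6-dimethoxyphenyl pivalate (aryl groups trans) | COc1cc(/C=C(CO[Si](C)(C)C(C)(C)C)/c2cc(C3OCCO3)cc(OC)c2O)cc(OC)c1OC(=O)C(C)(C)C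
F4 | step 6 | 4-[(1S,2R)-3-(tert-butyldimethylsilyloxy)-2-[5-(1,3-dioxolan-2-yl)-2-hydroxy-3-methoxyphenyl]-1-hydroxypropyl]-2,6-dimethoxyphenyl pivalate | COc1cc([C@@H](O)[C@@H](CO[Si](C)(C)C(C)(C)C)c2cc(C3OCCO3)cc(OC)c2O)cc(OC)c1OC(=O)C(C)(C)C
F5 | step 5 | 4-[(1Z)-3-hydroxyprop-1-en-1-yl]-2,6-dimethoxyphenyl pivalate | COc1cc(/C=C\CO)cc(OC)c1OC(=O)C(C)(C)C
F6 | step 5 | 4-[(2R,3S)-3-(hydroxymethyl)oxiran-2-yl]-2,6-dimethoxyphenyl pivalate (cis) | COc1cc([C@H]2O[C@H]2CO)cc(OC)c1OC(=O)C(C)(C)C
F7 | step 10 | 4-{(2S,3R)-3-(hydroxymethyl)-5-[(1E)-3-hydroxyprop-1-en-1-yl]-7-methoxy-2,3-dihydrobenzofuran-2-yl}-2,6-dimethoxyphenyl acetate | COc1cc([C@H]2Oc3c(OC)cc(/C=C/CO)cc3[C@@H]2CO)cc(OC)c1OC(C)=O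
F8 | step 10 | (2E)-3-[(2S,3R)-2-(4-acetoxy-3,5-dimethoxyphenyl)-3-{[(4-acetoxybenzoyl)oxy]methyl}-7-methoxy-2,3-dihydrobenzofuran-5-yl]prop-2-en-1-yl 4-acetoxybenzoate | COc1cc([C@H]2Oc3c(OC)cc(/C=C/COC(=O)c4ccc(OC(C)=O)cc4)cc3[C@@H]2COC(=O)c2ccc(OC(C)=O)cc2)cc(OC)c1OC(C)=O
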